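## Structural features

The target joins a 2,4,6-trihydroxybenzene-1,3-dicarbaldehyde to a cadinane-type octalin through a benzylic methine, C11, which also carries an isobutyl group. Ring A (C1–C2=C3–C8–C9–C10) and ring B (C3–C4–C5–C6–C7–C8) share the C3–C8 bond, and the trisubstituted alkene C2=C3 is endocyclic to ring A and exocyclic to ring B. Of the five stereocentres (1S, 4R, 7S, 8R, 11S in this numbering), C7 and C8 are vicinal and trans, the C4 methyl is cis to the C7 hydroxyisopropyl group and therefore axial on ring B, and the quaternary C1 stands directly next to the benzylic C11. The fragile groups are the tertiary alcohol (ionisation, elimination), the acid-sensitive C2=C3 alkene, the formylated phloroglucinol (acidic, chelating, easily oxidised) and, as long as C3 is a carbonyl group, the epimerisable axial methyl at C4. The real difficulty is the contiguous pair C1 (quaternary) and C11 (tertiary, benzylic), which an acyclic alkylation would have to set relative to each other and to ring B, together with the contra-thermodynamic configuration at C4. The key step uses the fact that C1 carries a methyl group and the ring methine C2: both can start as vinyl groups, so C1 is a non-stereogenic divinyl carbon until one vinyl group closes ring A onto an exocyclic methylene at C3. The conformationally locked ring B (equatorial tert-alkyl group at C7, axial hydrogen at C8) then decides which vinyl group reacts.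

## Logic of the disconnections

**29 ⇒ 27 (through 28).** The three aryl O–CH3 bonds and the O–Si bond are cut last. The free formylphloroglucinol is acidic, chelating and oxidation-prone, so it should appear only in the final flask; until then the arene is an inert trimethyl ether. The forward step must be a nucleophilic, non-Lewis-acidic dealkylation that spares the tertiary alcohol and the C2=C3 alkene. The ortho-formyl groups make each aryloxide a good leaving group for a thiolate.

**27 ⇒ 25 ⇒ 24.** The two aryl–CHO bonds are cut, each by way of an aryl–Br bond. Formyl groups would not survive hydroboration, oxidation and decarbonylation, and an electrophilic formylation under strong Lewis acid would ionise the tertiary C–O bond and endanger the alkene. The arene goes back to a plain trimethoxyphenyl group. The forward steps need bromination that is faster at the arene than at the hindered alkene, and a complete twofold halogen–lithium exchange.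

**24 ⇒ 20 (through 23 and 22).** The C1 methyl is traced back to a vinyl group, one carbon being added in the retrosynthetic sense. This makes the two carbon substituents that C1 contributes to ring formation identical one step further back, so C1 loses its stereogenicity there. The forward sequence demands anti-Markovnikov functionalisation of the monosubstituted alkene only, and a decarbonylation whose alkyl–metal intermediate cannot undergo β-hydride elimination; the β-carbon is the quaternary C1.

**20 ⇒ 19.** The C2=C3 bond is cut. This removes ring A and the C1 stereocentre at once and leaves ring B with a tether ending in a divinyl carbon. The forward step must discriminate two diastereotopic vinyl groups; the locked ring B is relied on for this.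

**19 ⇒ 17 ⇒ 16.** The two vinyl C=C bonds are traced to two CH2OH arms (through 18), and the diol to a cyclic malonate. A divinyl carbon is a masked malonate carbon, which reduces the quaternary centre to enolate alkylation chemistry. The forward steps need reduction of a hindered acylal and a twofold olefination of a non-enolisable 1,3-dialdehyde without deformylation.

**16 ⇒ 6 + 15.** The C1–C10 bond is cut. It is the most convergent bond, separating an aryl/isobutyl half from a ring B half, each with its stereocentres already fixed, and C1 needs no stereocontrol. The demand is an SN2 reaction of a hindered tertiary carbanion with a primary iodide. This is why 15 carries no free hydroxyl (silyl ether) and no enolisable ketone (the C3 methylene is installed before the coupling, so the axial C4 methyl can no longer epimerise under base).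

**6 ⇒ 3 + 4 ⇒ 1 + 2.** The C11–CH2 bond to the isobutyl group is cut, then the C11=C1 double bond. C11 lies β to two carbonyl groups, so it is set by a catalyst-controlled conjugate addition to an achiral, doubly activated acceptor. The demand is high facial selectivity with a di-ortho-substituted aryl group and a zinc reagent free of magnesium salts, because the uncatalysed addition of a Grignard reagent would be racemic.

**15 ⇒ 14 ⇒ 13 ⇒ 12 ⇒ 11 ⇒ 10 ⇒ 8 ⇒ 7.** In turn: C10–I (functional group change), the ester oxidation level, C3=CH2, O–Si, the tertiary C–O bond (hydration of the isopropenyl group), C8–C9 (enolate alkylation) and the C4–H/C5–H bonds (conjugate reduction). Ring B with 7S is the p-menthane skeleton of 7; the C3 carbonyl activates C8 for alkylation and then becomes the methylene. The demand is that the C4 methyl ends cis to the C7 substituent, which is the less stable epimer of the ketone and the minor outcome of chemical reduction with protonation. An ene-reductase sets it, and every later step while C3 is a carbonyl is non-epimerising: kinetic enolate, neutral hydration, non-basic methylenation.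

## Other disconnections considered

**Alternative 1:** The cut removes C1 from between C2 and C10: hydrindanone A1 is homologated with methyl 2-diazopropanoate A2 to the decalin β-keto ester A3. In the forward key step the diazo carbon adds to the C2 carbonyl under Lewis acid activation and C10 migrates to it, enlarging the five-membered ring to ring A.
- In its favour: the quaternary C1 is made with its methyl group already in place, so no one-carbon excision is needed; on this point it is better than the chosen plan. The C2 ketone can later give the C2=C3 alkene with unambiguous regiochemistry, because C1 is quaternary.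
- Against it: the migration must choose C10 over the ring-fusion carbon C3, and the C1 configuration depends on the face of addition and on the orientation of methyl versus ester in the migrating step. These are two selectivities with no obvious bias, compared with one group selection in the chosen plan. C3 is epimerisable in A1 and A3.
- Decisive point: the ester on C1 still has to become C11 with aryl, isobutyl and the correct configuration next to a quaternary carbon, at a late stage. The chosen plan sets C11 first by catalysis and makes C1 non-stereogenic until ring closure.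
- Step economy: Alternative 1 saves the three-step vinyl-to-methyl sequence but adds alkene formation from the ketone and the whole C11 elaboration, so it is expected to be longer overall.

**Alternative 2:** The cut removes two ring C–C bonds of the arene: malonyl dichloride A4, carried on C11, acylates both methylene carbons of the enolate of dimethyl 3-oxopentanedioate A5 (generated with a magnesium alkoxide), and the six-membered ring tautomerises to phloroglucinol diester A6.
- In its favour: the three phenols arrive free, so there is no O-demethylation and no bromination or organolithium chemistry on an electron-rich arene. On protecting-group economy for the phenols and on mildness at the very end it is the equal or the better of the chosen plan.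
- Against it: a monosubstituted malonyl dichloride with a bulky substituent readily forms an acyl ketene and O-acylates, so the twofold C-acylation is doubtful. The two esters must then be brought to the aldehyde level on a free phloroglucinol, where the intermediate o-hydroxybenzyl alcohols tend towards quinone methides; this needs protection, reduction, oxidation and deprotection.
- Decisive point: it does not touch the real problem. A4 already contains C1 and C11 with both configurations set and ring A closed.
- Comparison: structurally it moves the effort to the easy part of the molecule, mechanistically it is ionic acylation against metathesis, and in step count it is at best equal for the arene and adds nothing for the terpenoid half.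

**Alternative 3:** The cut is C1–C10: iodo alkenenitrile A7 is deprotonated at C3, and the delocalised anion (C1–C2–C3) displaces the primary iodide through C1 to give bicyclic nitrile A8, with the alkene left at C2=C3.
- In its favour: one metal-free operation forms the ring, the quaternary centre and the alkene position. Attack through C3 would need a four-membered ring, so the regiochemistry is secured by structure. The quaternary centre is formed intramolecularly, which is better than the intermolecular alkylation of a hindered Meldrum's acid anion in the chosen plan.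
- Equal points: as in the chosen plan, C1 is not stereogenic until ring closure, and the small cyano group should take the pseudoaxial site, so the same conformational argument applies. Conversion of the nitrile to methyl (reduction to the aldehyde, then deoxygenation) matches the vinyl-to-methyl sequence in length.
- Against it: the strong base meets C11–H, which is benzylic and allylic to the nitrile-bearing alkene, so the centre set earlier may be eroded. A7 also needs a one-carbon homologation at C3 and a condensation to a trisubstituted alkenenitrile, which costs steps.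
- Comparison: overall the two plans are close in length. The chosen plan keeps C11 away from strong base after it is set; Alternative 3 is kept as the fallback for the key step.

Key step: step 13

**Remarks before the steps**

- Assumption: the sense of induction of the phosphoramidite in step 2 cannot be predicted with certainty for a 2,6-dimethoxyaryl acceptor; the route is written for the ligand enantiomer that gives (S)-6.
- Remark: CIP descriptors switch without any change of geometry at C11 (R in 16 and 18) and at C1 (R in 20, 22 and 23), because substituent priorities change.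

## Steps

**Step 1**
Reactants: 1 2,4,6-trimethoxybenzaldehyde; 2 Meldrum's acid
Product: 3 2,2-dimethyl-5-[(2,4,6-trimethoxyphenyl)methylidene]-1,3-dioxane-4,6-dione
Conditions: pyrrolidine (10 mol%), AcOH (10 mol%), toluene, rt
Reagents that add atoms: none
Why: Knoevenagel condensation; the acidic dione condenses with the electron-rich, di-ortho-substituted aldehyde through its iminium ion, and no stereocentre is formed.

**Step 2**
Reactants: 3 arylidene Meldrum's acid; 4 isobutylmagnesium bromide
Product: 6 2,2-dimethyl-5-[(1S)-3-methyl-1-(2,4,6-trimethoxyphenyl)butyl]-1,3-dioxane-4,6-dione, via diisobutylzinc 5 (not isolated)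
Conditions: 4 (4 equiv), ZnCl2 (2 equiv), Et2O, 0 °C to rt, then 1,4-dioxane, filtration; Cu(OTf)2 (5 mol%), (1,1'-binaphthalene-2,2'-diyl) N,N-bis(1-phenylethyl)phosphoramidite (10 mol%, diastereomer with both phenylethyl centres opposite in descriptor to the binaphthyl axis, enantiomer giving (S)-6), DME, −40 °C to rt; aq. NH4Cl
Reagents that add atoms: none
Why: Copper-catalysed asymmetric conjugate addition of a dialkylzinc to an arylidene Meldrum's acid; the phosphoramidite–copper complex delivers the isobutyl group to one face of the benzylidene carbon and sets C11 (S), while the uncatalysed addition of the zinc reagent is slow, which is why the Grignard reagent is transmetallated and freed of magnesium salts first.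

**Step 3**
Reactants: 7 (S)-(+)-carvone
Product: 8 cis-dihydrocarvone, (2R,5S)-2-methyl-5-(prop-1-en-2-yl)cyclohexan-1-one
Conditions: ene-reductase OYE1 (cat.), NADP+ (cat.), glucose dehydrogenase (cat.), D-glucose (1.5 equiv), phosphate buffer pH 7.0, 30 °C
Reagents that add atoms: none
Why: Flavin-dependent ene-reductase (old yellow enzyme) reduction of an activated alkene; hydride adds to C5 and a proton to C4 in a trans fashion inside the active site, which is expected to fix C4 as R whatever the ring stereocentre and so to give the cis epimer that chemical reduction with protonation disfavours; the isolated isopropenyl alkene is not a substrate.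

**Step 4**
Reactants: 8 cis-dihydrocarvone
Product: 10 methyl 2-[(1R,3R,6S)-3-methyl-2-oxo-6-(prop-1-en-2-yl)cyclohexyl]acetate, via lithium enolate 9 (not isolated)
Conditions: LiN(iPr)2 (1.05 equiv), THF, −78 °C; methyl bromoacetate, DMPU, −78 to −40 °C; AcOH quench at −78 °C
Reagents that add atoms: methyl bromoacetate, COC(=O)CBr
Why: Kinetic enolate alkylation; deprotonation at the less substituted α-CH2 (C8) leaves the labile C4 centre untouched, and the electrophile should enter anti to the adjacent isopropenyl group and to the pseudoaxial C4 methyl, setting C8 trans to C7; the cold acidic quench prevents equilibration.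

**Step 5**
Reactants: 10 keto ester
Product: 11 methyl 2-[(1R,3R,6S)-6-(2-hydroxypropan-2-yl)-3-methyl-2-oxocyclohexyl]acetate
Conditions: Co(acac)2 (20 mol%), PhSiH3, O2 (1 atm), THF, rt
Reagents that add atoms: oxygen, O=O
Why: Mukaiyama hydration; hydrogen-atom transfer from a cobalt hydride to the 1,1-disubstituted alkene gives the tertiary radical, which is trapped by O2 and reduced to the Markovnikov tertiary alcohol under neutral conditions that spare the α-stereocentres, the ketone and the ester.

**Step 6**
Reactants: 11 hydroxy keto ester
Product: 12 methyl 2-[(1R,3R,6S)-3-methyl-2-oxo-6-{2-[(triethylsilyl)oxy]propan-2-yl}cyclohexyl]acetate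
Conditions: Et3SiOTf, 2,6-lutidine, CH2Cl2, −78 °C
Reagents that add atoms: triethylsilyl trifluoromethanesulfonate, CC[Si](CC)(CC)OS(=O)(=O)C(F)(F)F
Why: Silylation of the hindered tertiary alcohol with a silyl triflate; at −78 °C with a weak base the ketone is not enolised, and the ether later prevents tetrahydropyran formation by attack of the hydroxyl on the primary iodide and ionisation of a titanium alkoxide.

**Step 7**
Reactants: 12 silyl ether keto ester
Product: 13 methyl 2-[(1R,3R,6S)-3-methyl-2-methylidene-6-{2-[(triethylsilyl)oxy]propan-2-yl}cyclohexyl]acetate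
Conditions: Zn, CH2Br2, TiCl4, THF/CH2Cl2, 0 °C to rt
Reagents that add atoms: dibromomethane, BrCBr
Why: Takai–Lombardo methylenation; the non-basic zinc–titanium methylene reagent olefinates hindered, enolisable ketones without α-epimerisation and leaves the ester alone, so the axial C4 methyl is retained and from here on is no longer epimerisable.

**Step 8**
Reactants: 13 methylidene ester
Product: 14 2-[(1R,3R,6S)-3-methyl-2-methylidene-6-{2-[(triethylsilyl)oxy]propan-2-yl}cyclohexyl]ethan-1-ol
Conditions: LiAlH4, Et2O, 0 °C
Reagents that add atoms: none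
Why: Hydride reduction of the methyl ester to the primary alcohol; the alkene and the silyl ether are inert.

**Step 9**
Reactants: 14 primary alcohol
Product: 15 triethyl({2-[(1S,2R,4R)-2-(2-iodoethyl)-4-methyl-3-methylidenecyclohexyl]propan-2-yl}oxy)silane
Conditions: I2, PPh3, imidazole, CH2Cl2, 0 °C to rt
Reagents that add atoms: iodine, II
Why: Appel-type iodination through the alkoxyphosphonium ion with SN2 displacement at the primary carbon; no stereocentre is involved and imidazole buffers the silyl ether.

**Step 10**
Reactants: 6 monosubstituted Meldrum's acid; 15 iodide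
Product: 16 2,2-dimethyl-5-[(1R)-3-methyl-1-(2,4,6-trimethoxyphenyl)butyl]-5-{2-[(1R,3R,6S)-3-methyl-2-methylidene-6-{2-[(triethylsilyl)oxy]propan-2-yl}cyclohexyl]ethyl}-1,3-dioxane-4,6-dione
Conditions: Cs2CO3, DMF, 45 °C
Reagents that add atoms: none
Why: C-alkylation of the caesium salt of a 5-monosubstituted Meldrum's acid with an unbranched primary iodide; the planar cyclic dione anion is compact enough to form the quaternary carbon, and C1 is not a stereocentre here because its two acyl arms are identical.

**Step 11**
Reactants: 16 dialkylated Meldrum's acid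
Product: 17 2-[(1S)-3-methyl-1-(2,4,6-trimethoxyphenyl)butyl]-2-{2-[(1R,3R,6S)-3-methyl-2-methylidene-6-{2-[(triethylsilyl)oxy]propan-2-yl}cyclohexyl]ethyl}propane-1,3-diol
Conditions: LiAlH4, THF, 0 to 50 °C
Reagents that add atoms: none
Why: Exhaustive hydride reduction of both acylal carbonyl groups to the 2,2-disubstituted propane-1,3-diol with loss of the acetonide carbon; aryl ethers, alkene and silyl ether are inert.

**Step 12**
Reactants: 17 diol
Product: 19 triethyl({2-[(1S,2R,4R)-2-{3-ethenyl-3-[(1S)-3-methyl-1-(2,4,6-trimethoxyphenyl)butyl]pent-4-en-1-yl}-4-methyl-3-methylidenecyclohexyl]propan-2-yl}oxy)silane, via dialdehyde 18 (not isolated)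
Conditions: (COCl)2, DMSO, CH2Cl2, −78 °C; Et3N, −78 to 0 °C; then Ph3P=CH2 (8 equiv, from Ph3PCH3Br and KN(SiMe3)2, THF), −78 °C to rt
Reagents that add atoms: methyltriphenylphosphonium bromide, C[P+](c1ccccc1)(c1ccccc1)c1ccccc1.[Br-]
Why: Swern oxidation followed in the same flask by twofold Wittig methylenation; the non-enolisable 2,2-disubstituted malonaldehyde is olefinated before hydration or deformylation can intervene, and no stereocentre arises because both arms become identical vinyl groups.

**Step 13**
Reactants: 19 divinyl triene
Product: 20 (2R,4aR,5S,8R)-2-ethenyl-8-methyl-2-[(1S)-3-methyl-1-(2,4,6-trimethoxyphenyl)butyl]-5-{2-[(triethylsilyl)oxy]propan-2-yl}-2,3,4,4a,5,6,7,8-octahydronaphthalene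
Conditions: RuCl2(=CH-C6H4-2-OiPr)(H2IMes) (second-generation Hoveyda–Grubbs catalyst, 10 mol%), toluene (0.005 M), 80 °C, argon sparge
Reagents that add atoms: none
Why: After loss of its chelating styrene ether the catalyst exchanges with one of the monosubstituted vinyl groups on C1 to give a ruthenium alkylidene at C2, loading on the 1,1-disubstituted C3 methylene being much slower. This alkylidene adds to the exocyclic C3=CH2 through a ruthenacyclobutane whose collapse forms C2=C3 and releases the methylene carbon, finally as ethylene; the closest known reaction type is diastereotopic-group-selective ring-closing metathesis at a divinyl quaternary carbon. Ring A is closed in the six-membered mode as a cyclohexene with a trisubstituted endocyclic alkene, the only closure open to the system because the two vinyl groups share one carbon. The new stereocentre C1 is controlled by the substrate: the equatorial tert-alkyl group at C7 locks ring B, so C8–H is axial and the half-chair of the forming ring A is fixed. In that half-chair the C1 substituent that is pseudoaxial lies syn to the axial hydrogen on C9 and must be small, so closure should go through the vinyl group that leaves the CH(aryl)(isobutyl) group pseudoequatorial and the spectator vinyl pseudoaxial, which is the site of the C1 methyl in the target. The step needs group selectivity between the two vinyl groups and ring closure in preference to cross-metathesis; high dilution, the slow homodimerisation of neopentylic vinyl groups and the irreversible formation of the trisubstituted cyclohexene secure the latter. Because the two alkylidenes can interconvert by exchange with ethylene or substrate faster than either adds to the hindered methylene, the outcome should reflect the energy difference of the two ring-closing transition states. The silyl ether, the aryl ethers and the benzylic centre are not touched.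

**Step 14**
Reactants: 20 vinyl octalin
Product: 22 2-[(2R,4aR,5S,8R)-8-methyl-2-[(1S)-3-methyl-1-(2,4,6-trimethoxyphenyl)butyl]-5-{2-[(triethylsilyl)oxy]propan-2-yl}-2,3,4,4a,5,6,7,8-octahydronaphthalen-2-yl]ethan-1-ol, via alkylborane 21 (not isolated)
Conditions: 9-BBN, THF, 0 to 50 °C; then NaOH (3 M), H2O2 (30%), 0 °C to rt
Reagents that add atoms: hydrogen peroxide, OO
Why: Anti-Markovnikov hydroboration–oxidation; the bulky borane adds to the monosubstituted vinyl group and not to the hindered trisubstituted ring alkene, and oxidation replaces boron by hydroxyl at the terminal carbon.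

**Step 15**
Reactants: 22 primary alcohol
Product: 23 2-[(2R,4aR,5S,8R)-8-methyl-2-[(1S)-3-methyl-1-(2,4,6-trimethoxyphenyl)butyl]-5-{2-[(triethylsilyl)oxy]propan-2-yl}-2,3,4,4a,5,6,7,8-octahydronaphthalen-2-yl]acetaldehyde
Conditions: Dess–Martin periodinane, NaHCO3, CH2Cl2, rt
Reagents that add atoms: none
Why: Dess–Martin oxidation of the primary alcohol to the aldehyde under buffered, neutral conditions; the α-carbon is a methylene next to a quaternary carbon, so nothing can epimerise.

**Step 16**
Reactants: 23 aldehyde
Product: 24 (2S,4aR,5S,8R)-2,8-dimethyl-2-[(1S)-3-methyl-1-(2,4,6-trimethoxyphenyl)butyl]-5-{2-[(triethylsilyl)oxy]propan-2-yl}-2,3,4,4a,5,6,7,8-octahydronaphthalene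
Conditions: RhCl(PPh3)3 (1.1 equiv), toluene, 110 °C
Reagents that add atoms: none
Why: Tsuji–Wilkinson decarbonylation (formyl C–H oxidative addition, CO extrusion, C–H reductive elimination); the alkyl–rhodium intermediate has no β-hydrogen because its β-carbon is the quaternary C1, so only the methyl compound can form, and C1 has the target configuration because the vinyl group occupied the methyl site.

**Step 17**
Reactants: 24 trimethoxyphenyl octalin
Product: 25 (2S,4aR,5S,8R)-2-[(1S)-1-(3,5-dibromo-2,4,6-trimethoxyphenyl)-3-methylbutyl]-2,8-dimethyl-5-{2-[(triethylsilyl)oxy]propan-2-yl}-2,3,4,4a,5,6,7,8-octahydronaphthalene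
Conditions: NBS (2.1 equiv), MeCN, 0 °C to rt, dark
Reagents that add atoms: N-bromosuccinimide, O=C1CCC(=O)N1Br
Why: Electrophilic aromatic bromination at the two free ring positions, each activated by two ortho and one para methoxy group; under non-radical conditions this should be far faster than any reaction of the hindered trisubstituted alkene.

**Step 18**
Reactants: 25 dibromide
Product: 27 2,4,6-trimethoxy-5-[(1S)-1-[(2S,4aR,5S,8R)-2,8-dimethyl-5-{2-[(triethylsilyl)oxy]propan-2-yl}-2,3,4,4a,5,6,7,8-octahydronaphthalen-2-yl]-3-methylbutyl]benzene-1,3-dicarbaldehyde, via dilithioarene 26 (not isolated)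
Conditions: tBuLi (4.5 equiv), THF, −78 °C; DMF, −78 to 0 °C; aq. NH4Cl
Reagents that add atoms: N,N-dimethylformamide, CN(C)C=O
Why: Twofold bromine–lithium exchange followed by Bouveault-type formylation with DMF; each aryllithium is flanked by two methoxy groups, and the basic, low-temperature conditions spare the alkene and the silyl ether, which a Lewis-acid formylation would not.

**Step 19**
Reactants: 27 trimethoxy dialdehyde
Product: 29 5-[(1S)-1-[(2S,4aR,5S,8R)-5-(2-hydroxypropan-2-yl)-2,8-dimethyl-2,3,4,4a,5,6,7,8-octahydronaphthalen-2-yl]-3-methylbutyl]-2,4,6-trihydroxybenzene-1,3-dicarbaldehyde, via triethylsilyl ether 28 (not isolated)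
Conditions: NaSEt (10 equiv), DMF, 120 °C; then HCl (1 M), THF, rt
Reagents that add atoms: none
Why: SN2 O-demethylation of aryl methyl ethers by thiolate; every methoxy group is ortho to a formyl group, so each aryloxide is a good leaving group and the phenoxides formed resist further attack, and the dilute acid treatment protonates the phenoxides and cleaves the tertiary triethylsilyl ether without touching the alkene.

## Compound list

1 | 2,4,6-trimethoxybenzaldehyde | COc1cc(OC)c(C=O)c(OC)c1 | starting material
2 | Meldrum's acid (2,2-dimethyl-1,3-dioxane-4,6-dione) | CC1(C)OC(=O)CC(=O)O1 | starting material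
3 | 2,2-dimethyl-5-[(2,4,6-trimethoxyphenyl)methylidene]-1,3-dioxane-4,6-dione | COc1cc(OC)c(C=C2C(=O)OC(C)(C)OC2=O)c(OC)c1 | intermediate
4 | isobutylmagnesium bromide | CC(C)C[Mg]Br | starting material
5 | diisobutylzinc (not isolated) | CC(C)C[Zn]CC(C)C | intermediate
6 | 2,2-dimethyl-5-[(1S)-3-methyl-1-(2,4,6-trimethoxyphenyl)butyl]-1,3-dioxane-4,6-dione | CC(C)C[C@H](c1c(OC)cc(OC)cc1OC)C1C(=O)OC(C)(C)OC1=O | intermediate
7 | (S)-(+)-carvone, (5S)-2-methyl-5-(prop-1-en-2-yl)cyclohex-2-en-1-one | CC1=CC[C@H](C(C)=C)CC1=O | starting material
8 | cis-dihydrocarvone, (2R,5S)-2-methyl-5-(prop-1-en-2-yl)cyclohexan-1-one | O=C1[C@H](C)CC[C@H](C(C)=C)C1 | intermediate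
9 | lithium (3S,6R)-6-methyl-3-(prop-1-en-2-yl)cyclohex-1-en-1-olate (not isolated) | [Li]OC1=C[C@@H](C(C)=C)CC[C@H]1C | intermediate
10 | methyl 2-[(1R,3R,6S)-3-methyl-2-oxo-6-(prop-1-en-2-yl)cyclohexyl]acetate | O=C1[C@H](C)CC[C@H](C(C)=C)[C@H]1CC(=O)OC | intermediate
11 | methyl 2-[(1R,3R,6S)-6-(2-hydroxypropan-2-yl)-3-methyl-2-oxocyclohexyl]acetate | O=C1[C@H](C)CC[C@H](C(C)(C)O)[C@H]1CC(=O)OC | intermediate
12 | methyl 2-[(1R,3R,6S)-3-methyl-2-oxo-6-{2-[(triethylsilyl)oxy]propan-2-yl}cyclohexyl]acetate | O=C1[C@H](C)CC[C@H](C(C)(C)O[Si](CC)(CC)CC)[C@H]1CC(=O)OC | intermediate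
13 | methyl 2-[(1R,3R,6S)-3-methyl-2-methylidene-6-{2-[(triethylsilyl)oxy]propan-2-yl}cyclohexyl]acetate | C=C1[C@H](C)CC[C@H](C(C)(C)O[Si](CC)(CC)CC)[C@H]1CC(=O)OC | intermediate
14 | 2-[(1R,3R,6S)-3-methyl-2-methylidene-6-{2-[(triethylsilyl)oxy]propan-2-yl}cyclohexyl]ethan-1-ol | C=C1[C@H](C)CC[C@H](C(C)(C)O[Si](CC)(CC)CC)[C@H]1CCO | intermediate
15 | triethyl({2-[(1S,2R,4R)-2-(2-iodoethyl)-4-methyl-3-methylidenecyclohexyl]propan-2-yl}oxy)silane | C=C1[C@H](C)CC[C@H](C(C)(C)O[Si](CC)(CC)CC)[C@H]1CCI | intermediate
16 | 2,2-dimethyl-5-[(1R)-3-methyl-1-(2,4,6-trimethoxyphenyl)butyl]-5-{2-[(1R,3R,6S)-3-methyl-2-methylidene-6-{2-[(triethylsilyl)oxy]propan-2-yl}cyclohexyl]ethyl}-1,3-dioxane-4,6-dione | C=C1[C@H](C)CC[C@H](C(C)(C)O[Si](CC)(CC)CC)[C@H]1CCC2(C(=O)OC(C)(C)OC2=O)[C@H](CC(C)C)c3c(OC)cc(OC)cc3OC | intermediate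
17 | 2-[(1S)-3-methyl-1-(2,4,6-trimethoxyphenyl)butyl]-2-{2-[(1R,3R,6S)-3-methyl-2-methylidene-6-{2-[(triethylsilyl)oxy]propan-2-yl}cyclohexyl]ethyl}propane-1,3-diol | C=C1[C@H](C)CC[C@H](C(C)(C)O[Si](CC)(CC)CC)[C@H]1CCC(CO)(CO)[C@H](CC(C)C)c2c(OC)cc(OC)cc2OC | intermediate
18 | 2-[(1R)-3-methyl-1-(2,4,6-trimethoxyphenyl)butyl]-2-{2-[(1R,3R,6S)-3-methyl-2-methylidene-6-{2-[(triethylsilyl)oxy]propan-2-yl}cyclohexyl]ethyl}propanedial (not isolated) | C=C1[C@H](C)CC[C@H](C(C)(C)O[Si](CC)(CC)CC)[C@H]1CCC(C=O)(C=O)[C@H](CC(C)C)c2c(OC)cc(OC)cc2OC | intermediate
19 | triethyl({2-[(1S,2R,4R)-2-{3-ethenyl-3-[(1S)-3-methyl-1-(2,4,6-trimethoxyphenyl)butyl]pent-4-en-1-yl}-4-methyl-3-methylidenecyclohexyl]propan-2-yl}oxy)silane | C=C1[C@H](C)CC[C@H](C(C)(C)O[Si](CC)(CC)CC)[C@H]1CCC(C=C)(C=C)[C@H](CC(C)C)c2c(OC)cc(OC)cc2OC | intermediate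
20 | (2R,4aR,5S,8R)-2-ethenyl-8-methyl-2-[(1S)-3-methyl-1-(2,4,6-trimethoxyphenyl)butyl]-5-{2-[(triethylsilyl)oxy]propan-2-yl}-2,3,4,4a,5,6,7,8-octahydronaphthalene | CC(C)C[C@H](c1c(OC)cc(OC)cc1OC)[C@]1(C=C)C=C2[C@H](C)CC[C@H](C(C)(C)O[Si](CC)(CC)CC)[C@H]2CC1 | intermediate
21 | B-alkyl-9-borabicyclo[3.3.1]nonane adduct of 20, boron on the terminal carbon of the former vinyl group (not isolated) | CC(C)C[C@H](c1c(OC)cc(OC)cc1OC)[C@]1(CCB3C4CCCC3CCC4)C=C2[C@H](C)CC[C@H](C(C)(C)O[Si](CC)(CC)CC)[C@H]2CC1 | intermediate
22 | 2-[(2R,4aR,5S,8R)-8-methyl-2-[(1S)-3-methyl-1-(2,4,6-trimethoxyphenyl)butyl]-5-{2-[(triethylsilyl)oxy]propan-2-yl}-2,3,4,4a,5,6,7,8-octahydronaphthalen-2-yl]ethan-1-ol | CC(C)C[C@H](c1c(OC)cc(OC)cc1OC)[C@]1(CCO)C=C2[C@H](C)CC[C@H](C(C)(C)O[Si](CC)(CC)CC)[C@H]2CC1 | intermediate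
23 | 2-[(2R,4aR,5S,8R)-8-methyl-2-[(1S)-3-methyl-1-(2,4,6-trimethoxyphenyl)butyl]-5-{2-[(triethylsilyl)oxy]propan-2-yl}-2,3,4,4a,5,6,7,8-octahydronaphthalen-2-yl]acetaldehyde | CC(C)C[C@H](c1c(OC)cc(OC)cc1OC)[C@]1(CC=O)C=C2[C@H](C)CC[C@H](C(C)(C)O[Si](CC)(CC)CC)[C@H]2CC1 | intermediate
24 | (2S,4aR,5S,8R)-2,8-dimethyl-2-[(1S)-3-methyl-1-(2,4,6-trimethoxyphenyl)butyl]-5-{2-[(triethylsilyl)oxy]propan-2-yl}-2,3,4,4a,5,6,7,8-octahydronaphthalene | CC(C)C[C@H](c1c(OC)cc(OC)cc1OC)[C@]1(C)C=C2[C@H](C)CC[C@H](C(C)(C)O[Si](CC)(CC)CC)[C@H]2CC1 | intermediate
25 | (2S,4aR,5S,8R)-2-[(1S)-1-(3,5-dibromo-2,4,6-trimethoxyphenyl)-3-methylbutyl]-2,8-dimethyl-5-{2-[(triethylsilyl)oxy]propan-2-yl}-2,3,4,4a,5,6,7,8-octahydronaphthalene | CC(C)C[C@H](c1c(OC)c(Br)c(OC)c(Br)c1OC)[C@]1(C)C=C2[C@H](C)CC[C@H](C(C)(C)O[Si](CC)(CC)CC)[C@H]2CC1 | intermediate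
26 | 3,5-dilithio analogue of 25, lithium in place of both bromine atoms (not isolated) | CC(C)C[C@H](c1c(OC)c([Li])c(OC)c([Li])c1OC)[C@]1(C)C=C2[C@H](C)CC[C@H](C(C)(C)O[Si](CC)(CC)CC)[C@H]2CC1 | intermediate
27 | 2,4,6-trimethoxy-5-[(1S)-1-[(2S,4aR,5S,8R)-2,8-dimethyl-5-{2-[(triethylsilyl)oxy]propan-2-yl}-2,3,4,4a,5,6,7,8-octahydronaphthalen-2-yl]-3-methylbutyl]benzene-1,3-dicarbaldehyde | CC(C)C[C@H](c1c(OC)c(C=O)c(OC)c(C=O)c1OC)[C@]1(C)C=C2[C@H](C)CC[C@H](C(C)(C)O[Si](CC)(CC)CC)[C@H]2CC1 | intermediate
28 | 2,4,6-trihydroxy-5-[(1S)-1-[(2S,4aR,5S,8R)-2,8-dimethyl-5-{2-[(triethylsilyl)oxy]propan-2-yl}-2,3,4,4a,5,6,7,8-octahydronaphthalen-2-yl]-3-methylbutyl]benzene-1,3-dicarbaldehyde (not isolated) | CC(C)C[C@H](c1c(O)c(C=O)c(O)c(C=O)c1O)[C@]1(C)C=C2[C@H](C)CC[C@H](C(C)(C)O[Si](CC)(CC)CC)[C@H]2CC1 | intermediate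
29 | 5-[(1S)-1-[(2S,4aR,5S,8R)-5-(2-hydroxypropan-2-yl)-2,8-dimethyl-2,3,4,4a,5,6,7,8-octahydronaphthalen-2-yl]-3-methylbutyl]-2,4,6-trihydroxybenzene-1,3-dicarbaldehyde | CC(C)C[C@H](c1c(O)c(C=O)c(O)c(C=O)c1O)[C@]1(C)C=C2[C@H](C)CC[C@H](C(C)(C)O)[C@H]2CC1 | target

## Step count and least certain steps

Total step count: 19 (2 for the aryl fragment, 7 for the ring B fragment, 10 from the fragment coupling to the target).
Longest linear sequence: 17 steps (7 to 29, steps 3 to 19).

**Step 13 (key step).** The most likely failure is slow loading of the catalyst on the neopentylic vinyl groups combined with slow addition to the hindered 1,1-disubstituted alkene, so that catalyst decomposition and ruthenium-hydride alkene migration outrun ring closure. The second risk is an insufficient energy gap between the two half-chair transition states, giving poor discrimination of the diastereotopic vinyl groups. The fallback closes ring A by deconjugative cycloalkylation of an unsaturated nitrile; it sets out from 6 and 15 and returns at 24. Aminolysis with decarboxylation of 6 (aqueous NH3, dioxane, 100 °C) would give the primary amide (3S)-5-methyl-3-(2,4,6-trimethoxyphenyl)hexanamide F1, which is dehydrated (trifluoroacetic anhydride, pyridine) to the nitrile (3S)-5-methyl-3-(2,4,6-trimethoxyphenyl)hexanenitrile F2. Hydroboration of the methylidene group of 15 (9-BBN; NaBO3) gives the hydroxymethyl compound F3, which is oxidised (Dess–Martin periodinane) to the ring B aldehyde F4. Aldol addition of lithiated F2 to F4 at −78 °C gives the β-hydroxy nitrile F5, which is dehydrated (MsCl, Et3N; then DBU) to the iodo alkenenitrile F6. KN(SiMe3)2 in THF removes the γ-hydrogen at C3, and the cyano-stabilised allyl anion displaces the iodide through C1 to give the bicyclic nitrile F7, with C2=C3 in place and the small cyano group expected in the pseudoaxial site. Reduction with iBu2AlH gives the aldehyde F8, and Wolff–Kishner reduction (Huang–Minlon procedure) gives 24.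

**Step 2.** Poor facial selectivity is the main risk, because the di-ortho-methoxy aryl group is twisted out of conjugation and can coordinate copper or zinc; traces of magnesium salts would also open a racemic background addition. The fallback replaces asymmetric catalysis by resolution; it sets out from 3 and 4 and returns at 6. Uncatalysed addition of 4 to 3 (THF, −78 °C) gives the racemic adduct F9. Crystallisation of its salt with 1-phenylethylamine (whichever enantiomer gives the less soluble salt of the 1S acid) gives the diastereomerically enriched ammonium salt F10, and acidification returns 6.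

**Step 4.** Proton transfer between the enolate and the product ketone may erode the labile C4 configuration, scramble the regiochemistry or lead to dialkylation; self-condensation of the bromoacetate is a further drain. The fallback is a Stork enamine alkylation; it sets out from 8 and returns at 10. Condensation of 8 with pyrrolidine (TsOH cat., toluene, water separator) gives the less substituted enamine 1-[(3S,6R)-6-methyl-3-(prop-1-en-2-yl)cyclohex-1-en-1-yl]pyrrolidine F11. A(1,3) strain with the pyrrolidine ring holds the C4 methyl pseudoaxial, which is the required cis configuration, so material that has epimerised at C4 should be corrected at this stage. Alkylation with methyl bromoacetate (MeCN, 60 °C) anti to the pseudoaxial methyl, followed by buffered hydrolysis (AcOH, NaOAc, water, rt), returns 10.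

**Step 10.** The SN2 reaction of a tertiary carbanion flanked by the CH(aryl)(isobutyl) group may be slow enough for O-alkylation of the dione and base-induced elimination of the iodide to take over. The fallback is a Mitsunobu C-alkylation; it sets out from 6 and 14 and returns at 16. The acidic C–H of 6 is condensed directly with the primary alcohol 14 (PPh3, diisopropyl azodicarboxylate, toluene, 0 °C to rt), so the electrophile is an alkoxyphosphonium ion generated under neutral conditions and no free basic anion is present. This fallback skips 15 and makes no new compound (F0).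

**Step 12.** The basic ylide may cleave the 1,3-dialdehyde by retro-Claisen-type deformylation, or the second olefination next to the bulky C11 group may stall. The fallback builds the vinyl groups one at a time and never forms the 1,3-dialdehyde; it sets out from 17 and returns at 19. Monoacylation of 17 (pivaloyl chloride, pyridine, 0 °C) gives the monopivalate F12 as a mixture of C1 epimers that converges later. Oxidation (Dess–Martin periodinane) gives the aldehyde F13, Wittig methylenation gives the vinyl pivalate F14, and reduction with iBu2AlH gives the vinyl alcohol F15. Oxidation then gives the vinyl aldehyde F16, and a second Wittig methylenation gives 19.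

## Further compounds

F1 | step 13 | (3S)-5-methyl-3-(2,4,6-trimethoxyphenyl)hexanamide | CC(C)C[C@H](c1c(OC)cc(OC)cc1OC)CC(N)=O
F2 | step 13 | (3S)-5-methyl-3-(2,4,6-trimethoxyphenyl)hexanenitrile | CC(C)C[C@H](c1c(OC)cc(OC)cc1OC)CC#N
F3 | step 13 | hydroxymethyl compound from hydroboration of the methylidene group of 15 (CH2OH on C3, C3 configuration not defined, other centres as in 15) | OCC1[C@H](C)CC[C@H](C(C)(C)O[Si](CC)(CC)CC)[C@H]1CCI
F4 | step 13 | ring B aldehyde (CHO on C3, C3 configuration not defined, other centres as in 15) | O=CC1[C@H](C)CC[C@H](C(C)(C)O[Si](CC)(CC)CC)[C@H]1CCI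
F5 | step 13 | β-hydroxy nitrile from F2 and F4 (mixture at the two new centres) | CC(C)C[C@H](c1c(OC)cc(OC)cc1OC)C(C#N)C(O)C2[C@H](C)CC[C@H](C(C)(C)O[Si](CC)(CC)CC)[C@H]2CCI
F6 | step 13 | iodo alkenenitrile (alkene geometry and C3 configuration not defined) | CC(C)C[C@H](c1c(OC)cc(OC)cc1OC)C(C#N)=CC2[C@H](C)CC[C@H](C(C)(C)O[Si](CC)(CC)CC)[C@H]2CCI
F7 | step 13 | bicyclic nitrile, cyano group in place of the C1 methyl of 24 | CC(C)C[C@H](c1c(OC)cc(OC)cc1OC)[C@]1(C#N)C=C2[C@H](C)CC[C@H](C(C)(C)O[Si](CC)(CC)CC)[C@H]2CC1
F8 | step 13 | bicyclic aldehyde, formyl group in place of the C1 methyl of 24 | CC(C)C[C@H](c1c(OC)cc(OC)cc1OC)[C@]1(C=O)C=C2[C@H](C)CC[C@H](C(C)(C)O[Si](CC)(CC)CC)[C@H]2CC1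
F9 | step 2 | racemic 2,2-dimethyl-5-[3-methyl-1-(2,4,6-trimethoxyphenyl)butyl]-1,3-dioxane-4,6-dione | CC(C)CC(c1c(OC)cc(OC)cc1OC)C1C(=O)OC(C)(C)OC1=O
F10 | step 2 | 1-phenylethylammonium salt of 6 (hand of the amine not drawn) | CC(C)C[C@H](c1c(OC)cc(OC)cc1OC)C1=C([O-])OC(C)(C)OC1=O.CC([NH3+])c1ccccc1
F11 | step 4 | 1-[(3S,6R)-6-methyl-3-(prop-1-en-2-yl)cyclohex-1-en-1-yl]pyrrolidine | C1CCN(C1)C2=C[C@@H](C(C)=C)CC[C@H]2C
F0 | step 10 | none | none
F12 | step 12 | monopivalate of diol 17 (mixture of C1 epimers) | C=C1[C@H](C)CC[C@H](C(C)(C)O[Si](CC)(CC)CC)[C@H]1CCC(CO)(COC(=O)C(C)(C)C)[C@H](CC(C)C)c2c(OC)cc(OC)cc2OC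
F13 | step 12 | aldehyde pivalate (mixture of C1 epimers) | C=C1[C@H](C)CC[C@H](C(C)(C)O[Si](CC)(CC)CC)[C@H]1CCC(C=O)(COC(=O)C(C)(C)C)[C@H](CC(C)C)c2c(OC)cc(OC)cc2OC
F14 | step 12 | vinyl pivalate (mixture of C1 epimers) | C=C1[C@H](C)CC[C@H](C(C)(C)O[Si](CC)(CC)CC)[C@H]1CCC(C=C)(COC(=O)C(C)(C)C)[C@H](CC(C)C)c2c(OC)cc(OC)cc2OC
F15 | step 12 | vinyl alcohol (mixture of C1 epimers) | C=C1[C@H](C)CC[C@H](C(C)(C)O[Si](CC)(CC)CC)[C@H]1CCC(C=C)(CO)[C@H](CC(C)C)c2c(OC)cc(OC)cc2OC
F16 | step 12 | vinyl aldehyde (mixture of C1 epimers) | C=C1[C@H](C)CC[C@H](C(C)(C)O[Si](CC)(CC)CC)[C@H]1CCC(C=C)(C=O)[C@H](CC(C)C)c2c(OC)cc(OC)cc2OC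
A1 | alternative 1 | hydrindanone with the C2 carbonyl in a five-membered ring (C2, C3, C8, C9, C10) | O=C1[C@H]2[C@H](C)CC[C@H](C(C)(C)O[Si](CC)(CC)CC)[C@H]2CC1
A2 | alternative 1 | methyl 2-diazopropanoate | COC(=O)C(C)=[N+]=[N-]
A3 | alternative 1 | decalin β-keto ester with quaternary C1 | COC(=O)[C@]1(C)C(=O)[C@H]2[C@H](C)CC[C@H](C(C)(C)O[Si](CC)(CC)CC)[C@H]2CC1
A4 | alternative 2 | malonyl dichloride carried on C11 | CC(C)C[C@H](C(C(Cl)=O)C(Cl)=O)[C@]1(C)C=C2[C@H](C)CC[C@H](C(C)(C)OC(C)=O)[C@H]2CC1
A5 | alternative 2 | dimethyl 3-oxopentanedioate | COC(=O)CC(=O)CC(=O)OC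
A6 | alternative 2 | phloroglucinol diester with esters at the two formyl positions | CC(C)C[C@H](c1c(O)c(C(=O)OC)c(O)c(C(=O)OC)c1O)[C@]1(C)C=C2[C@H](C)CC[C@H](C(C)(C)OC(C)=O)[C@H]2CC1
A7 | alternative 3 | iodo alkenenitrile (alkene geometry and C3 configuration not defined) | CC(C)C[C@H](c1c(OC)cc(OC)cc1OC)C(C#N)=CC2[C@H](C)CC[C@H](C(C)(C)O[Si](CC)(CC)CC)[C@H]2CCI
A8 | alternative 3 | decalin with a nitrile in place of the C1 methyl | CC(C)C[C@H](c1c(OC)cc(OC)cc1OC)[C@]1(C#N)C=C2[C@H](C)CC[C@H](C(C)(C)O[Si](CC)(CC)CC)[C@H]2CC1
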